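**Plan**
1. Retrosynthetic cuts, in this order: the ester C–O bond at the C3 CH2O arm; O1–C7a of the dihydrofuran ring; C5–CH= of the propenal; C2–C3; the C3a–CH2 bond of a ring A arylacetic acid.
2. Enabling feature: in ring A, C7a stands para to the C5 propenal and lies between C7 (OMe) and C3a (alkyl). A C7a–F bond is therefore a vinylogous acyl fluoride with no ortho hydrogen, and the oxygen on C2 can reach it through a five-membered ring (O1, C2, C3, C3a, C7a).
3. Switch logic: fluorine first directs the lithiation that builds the ring A acid. It then stays inert while C5 carries bromine (aldol, hydride, palladium). The Heck reaction turns C5–Br into the acceptor and so arms C7a for closure at room temperature.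
4. Forward order: ring A acid, Evans imide, syn aldol with the ring B aldehyde (joins C2–C3), reduction and silylation, Heck reaction at C5, closure of the only new ring, desilylation, chemoselective esterification.
5. Stereochemistry: both centres come from one Evans syn aldol controlled by (R)-4-benzyloxazolidinone. The closure breaks no bond at C2 or C3, so the syn chain becomes the trans-(2R,3S) ring.

Key step: step 9

Assumption: locants O1, C2, C3, C3a, C4–C7, C7a are those of 2,3-dihydro-1-benzofuran; ring A is its benzo ring and ring B the 4-hydroxy-3-methoxyphenyl group; 1, 5, 8 and 21 are taken as catalogue compounds.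

**Step 1**
Reactants: 1 4-bromo-1-fluoro-2-methoxybenzene
Product: 3 1-allyl-5-bromo-2-fluoro-3-methoxybenzene, via aryllithium 2 (not isolated)
Conditions: LDA (1.05 equiv), THF, −78 °C; then CuBr·SMe2 (10 mol %), allyl bromide, −78 °C, slowly to rt
Reagents that add atoms: allyl bromide C=CCBr
Why: Fluorine is the strongest ortho-acidifying group of 1, so the bulky amide should remove the unhindered proton next to it (directed ortho-lithiation) below the temperature of LiF loss, and copper-catalysed allylation of 2 should give 3.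

**Step 2**
Reactants: 3 1-allyl-5-bromo-2-fluoro-3-methoxybenzene
Product: 4 2-(5-bromo-2-fluoro-3-methoxyphenyl)acetic acid
Conditions: RuCl3·xH2O (2 mol %), NaIO4 (4.1 equiv), MeCN/EtOAc/H2O, 0 °C to rt
Reagents that add atoms: sodium periodate [Na+].[O-]I(=O)(=O)=O
Why: RuO4 made in situ cleaves the terminal alkene to the acid with loss of one carbon (ruthenium tetroxide/periodate oxidative cleavage), and the ring, deactivated by F and Br, should react far more slowly than the alkene.

**Step 3**
Reactants: 4 2-(5-bromo-2-fluoro-3-methoxyphenyl)acetic acid; 5 (R)-4-benzyl-1,3-oxazolidin-2-one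
Product: 7 (R)-4-benzyl-3-[2-(5-bromo-2-fluoro-3-methoxyphenyl)acetyl]-1,3-oxazolidin-2-one, via mixed anhydride 6 (not isolated)
Conditions: PivCl, Et3N, THF, −20 °C; then LiCl, 5, −20 °C to rt
Reagents that add atoms: none
Why: N-acylation of the oxazolidinone through the mixed pivalic anhydride with LiCl/Et3N is the standard mild entry to Evans imides and needs no strong base next to the aryl halides.

**Step 4**
Reactants: 8 vanillin
Product: 9 3-methoxy-4-(triisopropylsilyloxy)benzaldehyde
Conditions: TIPSCl, imidazole, DMF, rt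
Reagents that add atoms: chlorotriisopropylsilane CC(C)[Si](Cl)(C(C)C)C(C)C
Why: This is a routine phenol silylation, and TIPS is chosen because it should survive boron triflate, hydride, carbonate at 90 °C and alkoxide.

**Step 5**
Reactants: 7 (R)-4-benzyl-3-[2-(5-bromo-2-fluoro-3-methoxyphenyl)acetyl]-1,3-oxazolidin-2-one; 9 3-methoxy-4-(triisopropylsilyloxy)benzaldehyde
Product: 12 (R)-4-benzyl-3-[(2R,3R)-2-(5-bromo-2-fluoro-3-methoxyphenyl)-3-hydroxy-3-[3-methoxy-4-(triisopropylsilyloxy)phenyl]propanoyl]-1,3-oxazolidin-2-one, via boron enolate 10 (not isolated), via boron aldolate 11 (not isolated)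
Conditions: n-Bu2BOTf, Et3N, CH2Cl2, −78 to 0 °C; 9, −78 to 0 °C; then pH 7 buffer, MeOH, 30% H2O2, 0 °C
Reagents that add atoms: none
Why: In this Evans syn aldol the (Z)-boron enolate 10 adds to 9 through a chair Zimmerman–Traxler transition state on the enolate face turned away from the benzyl group of the (R)-auxiliary, which should set both stereocentres as (2R,3R)-syn.

**Step 6**
Reactants: 12 syn aldol adduct
Product: 13 (1R,2S)-2-(5-bromo-2-fluoro-3-methoxyphenyl)-1-[3-methoxy-4-(triisopropylsilyloxy)phenyl]propane-1,3-diol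
Conditions: LiBH4, MeOH, THF, 0 °C
Reagents that add atoms: none
Why: Reductive removal of the Evans auxiliary with LiBH4/MeOH attacks the exocyclic imide carbonyl without retro-aldol, so both centres are kept (the descriptor of the aryl-bearing carbon changes to S by priority only).

**Step 7**
Reactants: 13 diol
Product: 14 (1R,2S)-2-(5-bromo-2-fluoro-3-methoxyphenyl)-1-[3-methoxy-4-(triisopropylsilyloxy)phenyl]-3-(triisopropylsilyloxy)propan-1-ol
Conditions: TIPSCl (1.05 equiv), imidazole, DMAP (cat.), CH2Cl2, 0 °C to rt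
Reagents that add atoms: chlorotriisopropylsilane CC(C)[Si](Cl)(C(C)C)C(C)C
Why: The bulky silyl chloride should react with the primary hydroxyl group much faster than with the hindered secondary benzylic one (steric chemoselection in silyl ether formation).

**Step 8**
Reactants: 14 bromo alcohol
Product: 16 (E)-3-{4-fluoro-3-[(1R,2S)-1-hydroxy-1-[3-methoxy-4-(triisopropylsilyloxy)phenyl]-3-(triisopropylsilyloxy)propan-2-yl]-5-methoxyphenyl}prop-2-enal, via diethyl acetal 15 (not isolated)
Conditions: acrolein diethyl acetal, Pd(OAc)2 (5 mol %), n-Bu4NOAc, K2CO3, KCl, DMF, 90 °C; then 1 M HCl, THF, 0 °C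
Reagents that add atoms: acrolein diethyl acetal C=CC(OCC)OCC; water O
Why: The Mizoroki–Heck reaction of aryl bromides with acrolein diethyl acetal under ligand-free acetate/carbonate conditions gives (E)-cinnamaldehyde acetals that mild acid opens to the enal, while the C–F bond is inert to zerovalent palladium and no stereocentre is touched.

**Step 9**
Reactants: 16 fluoro enal alcohol
Product: 19 (E)-3-{(2R,3S)-7-methoxy-2-[3-methoxy-4-(triisopropylsilyloxy)phenyl]-3-[(triisopropylsilyloxy)methyl]-2,3-dihydro-1-benzofuran-5-yl}prop-2-enal, via sodium alkoxide 17 (not isolated), via Meisenheimer adduct 18 (not isolated)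
Conditions: NaH (1.1 equiv), THF, 0 °C to rt
Reagents that add atoms: none
Why: NaH removes the only acidic proton of 16 and the C2 alkoxide 17 adds to C7a of ring A to give the Meisenheimer adduct 18, whose charge runs through C5 into the propenal oxygen, before fluoride leaves as insoluble NaF and ring A re-aromatises (addition–elimination SNAr). The closest known reaction type is the base-induced cyclisation of 2-(2-fluoroaryl)ethanols bearing a para acceptor to 2,3-dihydrobenzofurans. The one ring that forms (O1, C2, C3, C3a, C7a) closes in a 5-exo-trig sense with respect to the C7a=C7 bond. No lasting stereocentre is created (C7a of 18 is sp3 only in passing) and no bond at C2 or C3 is broken, so the (1R,2S)-syn array set by the auxiliary in step 5 is carried over as the trans-(2R,3S) ring, with the aryl group and the CH2O arm on opposite faces in the closing conformer. The step needs O-selectivity (C2–O, not the primary oxygen), secured by the slowly migrating TIPS ether; site selectivity on ring A, secured because only C7a bears a leaving group and it has no ortho hydrogen for an aryne path; and chemoselectivity against the enal, which holds because alkoxide addition to C=O or C=C is reversible while loss of fluoride is not.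

**Step 10**
Reactants: 19 bis-silyl dihydrobenzofuran
Product: 20 (E)-3-[(2R,3S)-2-(4-hydroxy-3-methoxyphenyl)-3-(hydroxymethyl)-7-methoxy-2,3-dihydro-1-benzofuran-5-yl]prop-2-enal
Conditions: TBAF (2.5 equiv), AcOH (2.5 equiv), THF, 0 °C to rt
Reagents that add atoms: none
Why: Fluoride cleaves both Si–O bonds (fluoride desilylation driven by the Si–F bond), and acetic acid buffers the phenoxide and alkoxide so that the enal and the benzylic aryl ether are not exposed to base.

**Step 11**
Reactants: 20 phenolic alcohol; 21 3-methylbutanoic acid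
Product: 22 [(2R,3S)-2-(4-hydroxy-3-methoxyphenyl)-7-methoxy-5-[(E)-3-oxoprop-1-enyl]-2,3-dihydro-1-benzofuran-3-yl]methyl 3-methylbutanoate
Conditions: PPh3, DIAD, THF, 0 °C to rt
Reagents that add atoms: none
Why: In the Mitsunobu esterification only the primary alcohol forms the alkoxyphosphonium ion, and the carboxylic acid is deprotonated in preference to the far less acidic phenol, so the ester should form at the CH2 group without phenol protection and without touching a stereocentre.

**Compound list**
1 | 4-bromo-1-fluoro-2-methoxybenzene | COc1cc(Br)ccc1F | starting material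
2 | (5-bromo-2-fluoro-3-methoxyphenyl)lithium | [Li]c1cc(Br)cc(OC)c1F | intermediate
3 | 1-allyl-5-bromo-2-fluoro-3-methoxybenzene | C=CCc1cc(Br)cc(OC)c1F | intermediate
4 | 2-(5-bromo-2-fluoro-3-methoxyphenyl)acetic acid | OC(=O)Cc1cc(Br)cc(OC)c1F | intermediate
5 | (R)-4-benzyl-1,3-oxazolidin-2-one | O=C1N[C@H](Cc2ccccc2)CO1 | starting material
6 | 2-(5-bromo-2-fluoro-3-methoxyphenyl)acetic pivalic anhydride | CC(C)(C)C(=O)OC(=O)Cc1cc(Br)cc(OC)c1F | intermediate
7 | (R)-4-benzyl-3-[2-(5-bromo-2-fluoro-3-methoxyphenyl)acetyl]-1,3-oxazolidin-2-one | O=C(Cc1cc(Br)cc(OC)c1F)N1[C@H](Cc2ccccc2)COC1=O | intermediate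
8 | vanillin (4-hydroxy-3-methoxybenzaldehyde) | COc1cc(C=O)ccc1O | starting material
9 | 3-methoxy-4-(triisopropylsilyloxy)benzaldehyde | COc1cc(C=O)ccc1O[Si](C(C)C)(C(C)C)C(C)C | intermediate
10 | (Z)-dibutylboron enolate of 7 | CCCCB(CCCC)O/C(=C\c1cc(Br)cc(OC)c1F)N1[C@H](Cc2ccccc2)COC1=O | intermediate
11 | O-dibutylboryl derivative (boron aldolate) of 12 | COc1cc([C@H](OB(CCCC)CCCC)[C@@H](c2cc(Br)cc(OC)c2F)C(=O)N2[C@H](Cc3ccccc3)COC2=O)ccc1O[Si](C(C)C)(C(C)C)C(C)C | intermediate
12 | (R)-4-benzyl-3-[(2R,3R)-2-(5-bromo-2-fluoro-3-methoxyphenyl)-3-hydroxy-3-[3-methoxy-4-(triisopropylsilyloxy)phenyl]propanoyl]-1,3-oxazolidin-2-one | COc1cc([C@H](O)[C@@H](c2cc(Br)cc(OC)c2F)C(=O)N2[C@H](Cc3ccccc3)COC2=O)ccc1O[Si](C(C)C)(C(C)C)C(C)C | intermediate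
13 | (1R,2S)-2-(5-bromo-2-fluoro-3-methoxyphenyl)-1-[3-methoxy-4-(triisopropylsilyloxy)phenyl]propane-1,3-diol | COc1cc([C@H](O)[C@@H](c2cc(Br)cc(OC)c2F)CO)ccc1O[Si](C(C)C)(C(C)C)C(C)C | intermediate
14 | (1R,2S)-2-(5-bromo-2-fluoro-3-methoxyphenyl)-1-[3-methoxy-4-(triisopropylsilyloxy)phenyl]-3-(triisopropylsilyloxy)propan-1-ol | COc1cc([C@H](O)[C@@H](c2cc(Br)cc(OC)c2F)CO[Si](C(C)C)(C(C)C)C(C)C)ccc1O[Si](C(C)C)(C(C)C)C(C)C | intermediate
15 | (1R,2S)-2-{5-[(E)-3,3-diethoxyprop-1-enyl]-2-fluoro-3-methoxyphenyl}-1-[3-methoxy-4-(triisopropylsilyloxy)phenyl]-3-(triisopropylsilyloxy)propan-1-ol | COc1cc([C@H](O)[C@@H](c2cc(/C=C/C(OCC)OCC)cc(OC)c2F)CO[Si](C(C)C)(C(C)C)C(C)C)ccc1O[Si](C(C)C)(C(C)C)C(C)C | intermediate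
16 | (E)-3-{4-fluoro-3-[(1R,2S)-1-hydroxy-1-[3-methoxy-4-(triisopropylsilyloxy)phenyl]-3-(triisopropylsilyloxy)propan-2-yl]-5-methoxyphenyl}prop-2-enal | COc1cc([C@H](O)[C@@H](c2cc(/C=C/C=O)cc(OC)c2F)CO[Si](C(C)C)(C(C)C)C(C)C)ccc1O[Si](C(C)C)(C(C)C)C(C)C | intermediate
17 | sodium alkoxide of 16 | COc1cc([C@H]([O-])[C@@H](c2cc(/C=C/C=O)cc(OC)c2F)CO[Si](C(C)C)(C(C)C)C(C)C)ccc1O[Si](C(C)C)(C(C)C)C(C)C.[Na+] | intermediate
18 | Meisenheimer adduct (C7a sp3 with F and O1, charge on the side-chain oxygen, sodium salt) | COc1cc([C@@H]2OC3(F)C(OC)=CC(=CC=C[O-])C=C3[C@H]2CO[Si](C(C)C)(C(C)C)C(C)C)ccc1O[Si](C(C)C)(C(C)C)C(C)C.[Na+] | intermediate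
19 | (E)-3-{(2R,3S)-7-methoxy-2-[3-methoxy-4-(triisopropylsilyloxy)phenyl]-3-[(triisopropylsilyloxy)methyl]-2,3-dihydro-1-benzofuran-5-yl}prop-2-enal | COc1cc([C@@H]2Oc3c(OC)cc(/C=C/C=O)cc3[C@H]2CO[Si](C(C)C)(C(C)C)C(C)C)ccc1O[Si](C(C)C)(C(C)C)C(C)C | intermediate
20 | (E)-3-[(2R,3S)-2-(4-hydroxy-3-methoxyphenyl)-3-(hydroxymethyl)-7-methoxy-2,3-dihydro-1-benzofuran-5-yl]prop-2-enal | COc1cc([C@@H]2Oc3c(OC)cc(/C=C/C=O)cc3[C@H]2CO)ccc1O | intermediate
21 | 3-methylbutanoic acid (isovaleric acid) | CC(C)CC(=O)O | starting material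
22 | [(2R,3S)-2-(4-hydroxy-3-methoxyphenyl)-7-methoxy-5-[(E)-3-oxoprop-1-enyl]-2,3-dihydro-1-benzofuran-3-yl]methyl 3-methylbutanoate | COc1cc([C@@H]2Oc3c(OC)cc(/C=C/C=O)cc3[C@H]2COC(=O)CC(C)C)ccc1O | target

**Totals**
Total step count: 11. Longest linear sequence: 10 (steps 1–3 and 5–11).

**Steps most likely to fail**

**Step 9 (ring closure).**
- What may go wrong: base-induced migration of the TIPS group from the primary oxygen to the C2 alkoxide, followed by closure through the wrong oxygen; or hydride transfer from the benzylic alkoxide to the enal.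
- The fallback sets out from 12 and returns at 20. It moves the closure to a stage at which the molecule holds neither a second oxygen nucleophile nor an aldehyde.
- LiOH/H2O2 (THF/H2O, 0 °C) should cleave the auxiliary from 12 to give the β-hydroxy acid F1.
- KHMDS (2.2 equiv) with 18-crown-6 in THF at 60 °C should close the ring in the carboxylate–alkoxide dianion to give the 5-bromo-dihydrobenzofuran-3-carboxylic acid F2. In this dianion the carboxylate shuts off deprotonation at C3, retro-aldol cleavage and β-elimination.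
- BH3·SMe2 (THF, 0 °C to rt) should reduce it to the primary alcohol F3.
- The Heck conditions of step 8 should then give the diethyl acetal F4 and, after mild acid, the enal F5.
- TBAF/AcOH should give 20.

**Step 8 (Heck reaction).**
- What may go wrong: β-hydride elimination from an arylpalladium alkoxide of the free C2 hydroxyl group (oxidation of the alcohol with hydrodebromination); loss of the aryl silyl ether in carbonate/DMF at 90 °C; ionisation at C2 during the acid hydrolysis.
- The fallback sets out from 14 and returns at 16. It builds the side chain in two mild C–C steps without any acetal.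
- Suzuki–Miyaura vinylation with potassium vinyltrifluoroborate (PdCl2(dppf), Et3N, n-PrOH, 80 °C) should give the styrene F6.
- Cross metathesis with crotonaldehyde (second-generation Hoveyda–Grubbs catalyst, CH2Cl2, 40 °C) should give the (E)-enal 16 directly.

**Step 1 (ortho-lithiation).**
- What may go wrong: competing deprotonation between OMe and Br, loss of lithium halide to arynes, or halogen migration.
- The fallback sets out from 1 and returns at 3. It replaces deprotonation by a sterically governed C–H borylation.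
- With [Ir(OMe)(cod)]2, dtbpy and B2pin2 (THF, 80 °C) only the C–H bond next to the small fluorine is open, because the other two lie next to bromine. This should give the pinacol boronate F7.
- Copper-catalysed allylation (CuCl, KOt-Bu, allyl bromide, THF, rt) leaves the C–Br bond untouched and should give 3.

**Further compounds**
F1 | step 9 | (2R,3R)-2-(5-bromo-2-fluoro-3-methoxyphenyl)-3-hydroxy-3-[3-methoxy-4-(triisopropylsilyloxy)phenyl]propanoic acid | COc1cc([C@H](O)[C@@H](c2cc(Br)cc(OC)c2F)C(=O)O)ccc1O[Si](C(C)C)(C(C)C)C(C)C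
F2 | step 9 | (2R,3R)-5-bromo-7-methoxy-2-[3-methoxy-4-(triisopropylsilyloxy)phenyl]-2,3-dihydro-1-benzofuran-3-carboxylic acid | COc1cc([C@@H]2Oc3c(OC)cc(Br)cc3[C@H]2C(=O)O)ccc1O[Si](C(C)C)(C(C)C)C(C)C
F3 | step 9 | {(2R,3S)-5-bromo-7-methoxy-2-[3-methoxy-4-(triisopropylsilyloxy)phenyl]-2,3-dihydro-1-benzofuran-3-yl}methanol | COc1cc([C@@H]2Oc3c(OC)cc(Br)cc3[C@H]2CO)ccc1O[Si](C(C)C)(C(C)C)C(C)C
F4 | step 9 | {(2R,3S)-5-[(E)-3,3-diethoxyprop-1-enyl]-7-methoxy-2-[3-methoxy-4-(triisopropylsilyloxy)phenyl]-2,3-dihydro-1-benzofuran-3-yl}methanol | COc1cc([C@@H]2Oc3c(OC)cc(/C=C/C(OCC)OCC)cc3[C@H]2CO)ccc1O[Si](C(C)C)(C(C)C)C(C)C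
F5 | step 9 | (E)-3-{(2R,3S)-3-(hydroxymethyl)-7-methoxy-2-[3-methoxy-4-(triisopropylsilyloxy)phenyl]-2,3-dihydro-1-benzofuran-5-yl}prop-2-enal | COc1cc([C@@H]2Oc3c(OC)cc(/C=C/C=O)cc3[C@H]2CO)ccc1O[Si](C(C)C)(C(C)C)C(C)C
F6 | step 8 | (1R,2S)-2-(5-ethenyl-2-fluoro-3-methoxyphenyl)-1-[3-methoxy-4-(triisopropylsilyloxy)phenyl]-3-(triisopropylsilyloxy)propan-1-ol | COc1cc([C@H](O)[C@@H](c2cc(C=C)cc(OC)c2F)CO[Si](C(C)C)(C(C)C)C(C)C)ccc1O[Si](C(C)C)(C(C)C)C(C)C
F7 | step 1 | 2-(5-bromo-2-fluoro-3-methoxyphenyl)-4,4,5,5-tetramethyl-1,3,2-dioxaborolane | COc1cc(Br)cc(B2OC(C)(C)C(C)(C)O2)c1F
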